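Starting material over catalyst is 2.27 in amber, 3.64 in grey and 5.45 in red, and that ratio is the number of turns the average catalyst has to make to use up the charge.

all flasks: reagent 0.780 M; free catalyst 110 mM (in portions, 4); time 1.0 h
- amber: starting material 0.25 M; the portions of free catalyst follow each other after 15 min, the first at the start
- grey: starting material 0.40 M; the portions of free catalyst follow each other after 15 min, the first at the start
- red: starting material 0.60 M; the portions of free catalyst follow each other after 15 min, the first at the start

    catalyst intermediate C ⇌ by-product + catalyst intermediate D (K1 = 10 M, k1 = 0.050 s⁻¹)
    catalyst intermediate A → catalyst intermediate B (k2 = 0.0072 s⁻¹)
    starting material + free catalyst → catalyst intermediate A (k3 = 0.023 M⁻¹ s⁻¹)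
    reagent + catalyst intermediate B ⇌ catalyst intermediate C (K4 = 1.8 M⁻¹, k4 = 0.012 M⁻¹ s⁻¹)
    catalyst intermediate D → free catalyst + product (k5 = 0.0082 s⁻¹)

1. [product] at the end for amber, grey, red, in this order
2. how the row runs (falls all the way / falls, then rises / rises, then falls / hardly changes / rises all the way)

- "hardly changes" means that all values lie within two and a half points (for a concentration: within two and a half percent of the largest)
- run time (amber): 1.0 h

So I reckon how long one turn takes. Catalyst intermediates A, C and D go forward at their own rate constants, with no partner to wait for. The sum of their mean lives is 4.68 min, and I call it the fixed time. Two waits come on top. Free catalyst waits the reciprocal of its rate constant times the starting material present, and catalyst intermediate B waits likewise on the reagent. I neglect the fall back from catalyst intermediate C to catalyst intermediate B, which makes no difference in amber.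

Now the settings, by hand. The portions come first: with the catalyst arriving in 4 steps 15 min apart, the catalyst present averages 68.8 mM over the run, against the 110 mM charged.

Next comes the starting material. I take each flask where half its charge is spent, with the reagent down by the same amount. A turn then lasts 12.6 min in amber, 10.7 min in grey and 9.99 min in red. Mean catalyst times run time over turn time gives an estimated output of 0.327 M for amber, 0.386 M for grey and 0.413 M for red.

The starting material is the limiting reagent in red, and amber's estimated output stands above its charge, so for amber I commit to the charge, 0.25 M. Grey's and red's estimated outputs lie below their charges , so I commit to those outputs, and my row rises all the way.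

The forecast, lower than mine in each flask , gives 0.19 M, 0.28 M and 0.37 M, a row that rises all the way, and says “Red is limited more by catalyst time and falling reagent”.

The flask gives 0.227 M, 0.318 M and 0.382 M, a row that rises all the way, with my figures above it in each flask . Red ends with 24.2% of its starting material and 48% of its reagent left. Adding the waits at those amounts to the fixed time gives a turn of 13.4 min, and free catalyst's wait is 37.4% of it, while red's free catalyst stands at 33.9%. The same sum for grey, with 10.0% of its starting material and 57% of its reagent left, gives 69.9%, while grey's free catalyst stands at 61.9%.

The rate constants were chosen freely, and the outcome is calculated.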